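**Retrosynthetic overview**

1. The target comes from a ten-membered 6,9-dione that already carries the C3 acetate, the C8 epoxy ester and the C7 acrylate. Reagent-controlled reduction of both enone carbonyls and trans-lactonisation of O6 onto C12 finish the synthesis.
2. The ten-membered ring comes from glycol cleavage of the C6–C9 bond of a cis-bicyclo[6.2.0]decadiene-1,8-diol: the eight-membered ring grows by the two cyclobutane carbons C7 and C8.
3. The cyclobutane comes from a [2+2] cycloaddition of a C5 vinylketene (C7, C8, C11–C13, from dimethyl itaconate) to the C6=C9 enediol derivative (O6 silyl, O9 epoxy ester) of an eight-membered acyloin. The four-membered ring is the template on which C7 and C8 are set, and the epoxy acyl group is relayed from O9 to O8.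
4. The eight-membered ring is (1Z,5Z)-1,5-dimethylcycloocta-1,5-diene, oxidised at C3, C9 and C6. Ring order: eight-membered ring (bought), cyclobutane, ten-membered ring, γ-lactone last; the oxirane is brought in ready-made.
5. Enabling feature: C10(Me)=C1–C2–C3–C4(Me)=C5 together with C6 and C9 of the ten-membered ring are the eight ring atoms, both methyl groups and both Z double bonds of the isoprene dimer. C6 and C9, which flank the missing C7–C8 unit, both bear oxygen in the target, so the bond between them can be built and then cut as a 1,2-diol.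

Key step: step 18

Remark: labels C1–C15 in the text follow germacrane numbering of the target (C12 lactone carbonyl on O6, C13 exocyclic methylene, C14 on C10, C15 on C4), while systematic names of the monocyclic eight-membered compounds use their own locants; technical 1,5-dimethylcycloocta-1,5-diene is assumed to be freed from its 1,6-dimethyl isomer by fractional distillation before use.

**Route**

Step 1
Reactants: 1 (1Z,5Z)-1,5-dimethylcycloocta-1,5-diene
Product: 2 rac-(2Z,6Z)-2,6-dimethylcycloocta-2,6-dien-1-ol
Conditions: SeO2 (0.3 equiv), tert-butyl hydroperoxide (1.1 equiv), CH2Cl2, 0 °C to rt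
Reagents that add atoms: tert-butyl hydroperoxide CC(C)(C)OO; selenium dioxide O=[Se]=O (oxygen carrier)
Why: Riley oxidation (ene reaction of SeO2, then [2,3]-sigmatropic shift) hydroxylates a trisubstituted ring alkene at the ring CH2 on its methyl-bearing carbon without moving the double bond, and with about one equivalent of oxidant mainly one of the two equivalent alkenes should react (diol and unreacted 1 are separated and recycled).

Step 2
Reactants: 2 rac-2,6-dimethylcycloocta-2,6-dien-1-ol
Product: 3 (2Z,6Z)-2,6-dimethylcycloocta-2,6-dien-1-one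
Conditions: MnO2 (excess), CH2Cl2, rt
Reagents that add atoms: none
Why: MnO2 oxidation of the allylic alcohol gives the achiral enone, which erases the racemic centre so that it can be reset under catalyst control.

Step 3
Reactants: 3 2,6-dimethylcycloocta-2,6-dien-1-one
Product: 4 (1S,2Z,6Z)-2,6-dimethylcycloocta-2,6-dien-1-ol
Conditions: (R)-2-methyl-CBS-oxazaborolidine (0.1 equiv), BH3·SMe2 (0.7 equiv), THF, −20 °C; MeOH, then aqueous work-up
Reagents that add atoms: none
Why: CBS reduction in which the methyl-bearing alkenyl carbon is the large and the ring CH2 the small carbonyl substituent, so the (R)-oxazaborolidine should deliver hydride to the face that gives the S carbinol, the future C3.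

Step 4
Reactants: 4 (1S)-2,6-dimethylcycloocta-2,6-dien-1-ol
Product: 5 tert-butyl{[(1S,2Z,6Z)-2,6-dimethylcycloocta-2,6-dien-1-yl]oxy}dimethylsilane
Conditions: tert-butyl(chloro)dimethylsilane, imidazole, DMF, rt
Reagents that add atoms: tert-butyl(chloro)dimethylsilane CC(C)(C)[Si](C)(C)Cl
Why: Silyl ether formation protects O3 through the base and hydride steps without touching the stereocentre.

Step 5
Reactants: 5 silyl ether of 4
Product: 6 (5S,2Z,6Z)-5-[tert-butyl(dimethyl)silyl]oxy-2,6-dimethylcycloocta-2,6-dien-1-ol (both C1 epimers)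
Conditions: SeO2 (0.5 equiv), tert-butyl hydroperoxide (2 equiv), CH2Cl2, rt
Reagents that add atoms: tert-butyl hydroperoxide CC(C)(C)OO; selenium dioxide O=[Se]=O (oxygen carrier)
Why: A second Riley oxidation should attack the remaining unfunctionalised alkene at its ring CH2 next to the methyl-bearing carbon (C9), ring CH2 being preferred over methyl and over the hindered silyloxy-substituted alkene; both epimers of the new carbinol converge in step 6.

Step 6
Reactants: 6 allylic alcohol (C1 epimers)
Product: 7 (5S,2Z,6Z)-5-[tert-butyl(dimethyl)silyl]oxy-2,6-dimethylcycloocta-2,6-dien-1-one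
Conditions: MnO2 (excess), CH2Cl2, rt
Reagents that add atoms: none
Why: MnO2 oxidises the allylic alcohol chemoselectively to the conjugated C9 ketone.

Step 7
Reactants: 7 silyloxy enone
Product: 9 (5S,2Z,6Z)-5-[tert-butyl(dimethyl)silyl]oxy-8-hydroxy-2,6-dimethylcycloocta-2,6-dien-1-one (both C8 epimers), via potassium dienolate 8 (not isolated)
Conditions: KN(SiMe3)2 (1.1 equiv), THF, −78 °C; 2-(phenylsulfonyl)-3-phenyloxaziridine, −78 °C; AcOH quench
Reagents that add atoms: 2-(phenylsulfonyl)-3-phenyloxaziridine O=S(=O)(c1ccccc1)N1OC1c1ccccc1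
Why: Kinetic deprotonation at the only α′ position (C6, also allylic to C4=C5) gives the cross-conjugated dienolate, which the N-sulfonyloxaziridine hydroxylates at carbon (enolate oxidation); the new C6 centre is a mixture of no consequence because it becomes trigonal in step 11.

Step 8
Reactants: 9 α′-hydroxy enone
Product: 10 (5S,2Z,6Z)-5,8-bis[tert-butyl(dimethyl)silyloxy]-2,6-dimethylcycloocta-2,6-dien-1-one (both C8 epimers)
Conditions: tert-butyldimethylsilyl triflate, 2,6-lutidine, CH2Cl2, −78 to 0 °C
Reagents that add atoms: tert-butyldimethylsilyl trifluoromethanesulfonate CC(C)(C)[Si](C)(C)OS(=O)(=O)C(F)(F)F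
Why: Silyl triflate silylation of the hindered α-hydroxy ketone; the tert-butyldimethylsilyl group is chosen because it should not migrate between the two oxygens of the enediolate formed in step 11.

Step 9
Reactants: 11 (E)-2-methylbut-2-en-1-ol
Product: 12 [(2R,3R)-2,3-dimethyloxiran-2-yl]methanol
Conditions: Ti(OiPr)4 (0.1 equiv), D-(−)-diisopropyl tartrate (0.12 equiv), tert-butyl hydroperoxide, 4 Å molecular sieves, CH2Cl2, −20 °C
Reagents that add atoms: tert-butyl hydroperoxide CC(C)(C)OO
Why: Sharpless asymmetric epoxidation of the E trisubstituted allylic alcohol, in which the D-(−)-tartrate catalyst delivers oxygen to the face that gives the (2R,3R)-epoxy alcohol and so sets both oxirane stereocentres (cis methyl groups).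

Step 10
Reactants: 12 (2R,3R)-epoxy alcohol
Product: 13 (2S,3R)-2,3-dimethyloxirane-2-carboxylic acid
Conditions: RuCl3·xH2O (2 mol %), NaIO4 (3 equiv), CCl4/MeCN/H2O, rt
Reagents that add atoms: sodium periodate [Na+].[O-]I(=O)(=O)=O; water O
Why: RuO4 generated from RuCl3 and NaIO4 oxidises the primary alcohol to the acid without opening the oxirane, the change of the C2 descriptor from R to S being only a change of substituent priorities.

Step 11
Reactants: 10 bis-silyloxy ketone; 13 (2S,3R)-2,3-dimethyloxirane-2-carboxylic acid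
Product: 16 (5S,1Z,3Z,7Z)-2,5-bis[tert-butyl(dimethyl)silyloxy]-4,8-dimethylcycloocta-1,3,7-trien-1-yl (2S,3R)-2,3-dimethyloxirane-2-carboxylate, via acid chloride 14 (not isolated), via potassium enolate 15 (not isolated)
Conditions: 13, 1-chloro-N,N,2-trimethylprop-1-en-1-amine, CH2Cl2, 0 °C; separately 10, KN(SiMe3)2, THF, −78 °C; acid chloride solution added at −78 °C, then −40 °C
Reagents that add atoms: none
Why: The acid chloride is formed under neutral conditions with the α-chloroenamine and the tetrasubstituted potassium enolate is acylated on oxygen (enol ester formation) because its carbon terminus is fully substituted, which puts the weak acyloxy donor on C9 and leaves the strong silyloxy donor on C6 so that the C6=C9 bond is polarised for step 14.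

Step 12
Reactants: 17 dimethyl itaconate
Product: 18 3-(methoxycarbonyl)but-3-enoic acid
Conditions: LiOH (1.0 equiv), THF/H2O, 0 °C; aqueous HCl
Reagents that add atoms: lithium hydroxide [Li+].[OH-]
Why: Partial saponification, in which the unconjugated ester is more electrophilic than the acrylate ester and should be cleaved selectively by one equivalent of hydroxide.

Step 13
Reactants: 18 3-(methoxycarbonyl)but-3-enoic acid
Product: 19 methyl 4-chloro-2-methylidene-4-oxobutanoate
Conditions: (COCl)2, DMF (cat.), CH2Cl2, 0 °C to rt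
Reagents that add atoms: oxalyl chloride ClC(=O)C(=O)Cl
Why: Standard conversion of the acid into the acyl chloride that serves as ketene precursor.

Step 14
Reactants: 16 enol ester; 19 methyl 4-chloro-2-methylidene-4-oxobutanoate
Product: 21 methyl (3S,6R,7S,9R)-3,6-bis[tert-butyl(dimethyl)silyloxy]-9-[(2S,3R)-2,3-dimethyloxirane-2-carbonyloxy]-8-oxo-6,9-cyclogermacra-1(10)Z,4Z,11(13)-trien-12-oate (cis-fused cyclobutanone), via vinylketene 20 (not isolated)
Conditions: 19 added slowly to 16 and Et3N, toluene, rt to 40 °C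
Reagents that add atoms: none
Why: Ketene–enol ether [2+2] cycloaddition in which the electron-poor vinylketene formed by dehydrochlorination is attacked at its carbonyl carbon by C9 (β to the silyloxy donor) and its enolate carbon closes onto the silyloxy-stabilised cation at C6, so C8 is bound to C9 and C7 to C6 with cis ring fusion; the ketene should approach the convex face of the tub-shaped triene anti to the pseudo-axial C3 silyloxy group, and the acidic C7–H equilibrates under Et3N so that the acrylate lies cis to the ring-fusion oxygens and trans to the C5 vinyl carbon.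

Step 15
Reactants: 21 cyclobutanone
Product: 23 methyl (3S,6R,7R,8S,9S)-3,6-bis[tert-butyl(dimethyl)silyloxy]-8-[(2S,3R)-2,3-dimethyloxirane-2-carbonyloxy]-9-hydroxy-6,9-cyclogermacra-1(10)Z,4Z,11(13)-trien-12-oate, via cyclobutanol 22 (not isolated)
Conditions: NaBH4, MeOH/THF, −78 to −40 °C; AcOH; crude material, DBU (0.2 equiv), CH2Cl2, 0 °C to rt
Reagents that add atoms: none
Why: Hydride reduction followed by 1,2-acyl migration, in which borohydride attacks the strained ketone anti to the C7 acrylate and the C9 acyloxy group that flank it on the same face and so sets C8 with its oxygen cis to both, and base then moves the acyl group through the cis-fused orthoester from the tertiary O9 to the secondary O8, which frees the C9 hydroxyl needed in step 18.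

Step 16
Reactants: 23 C8 ester, C9 alcohol
Product: 24 methyl (3S,6R,7R,8S,9S)-8-[(2S,3R)-2,3-dimethyloxirane-2-carbonyloxy]-3,6,9-trihydroxy-6,9-cyclogermacra-1(10)Z,4Z,11(13)-trien-12-oate
Conditions: HF·pyridine, pyridine, THF, 0 °C to rt
Reagents that add atoms: none
Why: Fluoride-mediated desilylation with buffered HF·pyridine removes both silyl ethers, while the weakly acidic medium should leave the electron-poor oxirane and the tertiary γ-hydroxy ester (no lactonisation) unchanged.

Step 17
Reactants: 24 triol
Product: 25 methyl (3S,6R,7R,8S,9S)-3-acetoxy-8-[(2S,3R)-2,3-dimethyloxirane-2-carbonyloxy]-6,9-dihydroxy-6,9-cyclogermacra-1(10)Z,4Z,11(13)-trien-12-oate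
Conditions: Ac2O, pyridine, CH2Cl2, 0 °C to rt
Reagents that add atoms: acetic anhydride CC(=O)OC(C)=O
Why: Acetylation without acylation catalyst esterifies only the secondary allylic C3 hydroxyl, the two tertiary cyclobutanols being inert, which installs the C3 acetate of the target.

Step 18
Reactants: 25 ring-fusion diol
Product: 26 methyl (3S,7R,8S)-3-acetoxy-8-[(2S,3R)-2,3-dimethyloxirane-2-carbonyloxy]-6,9-dioxogermacra-1(10)Z,4Z,11(13)-trien-12-oate
Conditions: Pb(OAc)4 (1.1 equiv), pyridine (2 equiv), CH2Cl2, −20 to 0 °C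
Reagents that add atoms: none
Why: Pb(OAc)4 esterifies the cis-1,2-diol at the ring fusion (C6–OH, C9–OH) to a five-membered cyclic lead diester, whose two-electron collapse breaks the C6–C9 bond and gives the two ketones (Criegee glycol cleavage), so the cyclobutane and the eight-membered ring merge into the ten-membered ring (8 to 10, the ring grows by C7 and C8). The closest known reaction type is the two-carbon ring expansion by cleavage of the ring-fusion diol of [2+2] adducts of acyloin-derived enediol ethers to medium-ring 1,4-diones. No ring is closed in this step: the ten-membered ring arises by scission of the bond shared by the four- and eight-membered rings. No stereocentre is created; C6 and C9 become trigonal, C7 and C8 keep the configuration fixed on the rigid bicycle in steps 14 and 15, C3 is untouched, and both trisubstituted double bonds keep the Z geometry that the eight-membered ring enforced. The step needs chemoselective cleavage of this one glycol and preservation of the epimerisable C7 centre: the di-tertiary cis diol is the only free 1,2-diol (O8 and O3 are acylated), and its cleavage is driven by release of the cyclobutane strain and so should run at −20 °C under nearly neutral conditions, where enolisation of the new C6 ketone toward C7 and β-elimination of the C8 acyloxy group should not compete.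

Step 19
Reactants: 26 ten-membered 6,9-dione
Product: 28 (3S,6R,7S,8S,9R)-3-acetoxy-9-hydroxy-8-[(2S,3R)-2,3-dimethyloxirane-2-carbonyloxy]germacra-1(10)Z,4Z,11(13)-trien-12,6-olide, via diol ester 27 (not isolated)
Conditions: (R)-2-methyl-CBS-oxazaborolidine (0.5 equiv), catecholborane (3 equiv), toluene/CH2Cl2, −78 °C; aqueous work-up; pyridinium p-toluenesulfonate (cat.), CH2Cl2, rt
Reagents that add atoms: none
Why: Double CBS reduction in which the alkenyl carbons C5 and C10 act as the large groups, so the (R)-oxazaborolidine should deliver hydride to give the 6R and 9R allylic alcohols (1,2-reduction, esters and oxirane untouched), after which acid catalysis closes the γ-lactone from O6 onto the acrylate ester, trans-fused because C6–O and C7–C11 lie on opposite faces; O8 is acylated and a lactone from O9 would be six-membered, so only the 6,12-lactone should form.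

**Compound list**

1 | (1Z,5Z)-1,5-dimethylcycloocta-1,5-diene | C1/C=C(/C)CC/C=C(/C)C1 | starting material
2 | rac-(2Z,6Z)-2,6-dimethylcycloocta-2,6-dien-1-ol | C1C/C=C(/C)C(O)C/C=C1/C | intermediate
3 | (2Z,6Z)-2,6-dimethylcycloocta-2,6-dien-1-one | C1C/C=C(/C)C(=O)C/C=C1/C | intermediate
4 | (1S,2Z,6Z)-2,6-dimethylcycloocta-2,6-dien-1-ol | C1C/C=C(/C)[C@@H](O)C/C=C1/C | intermediate
5 | tert-butyl{[(1S,2Z,6Z)-2,6-dimethylcycloocta-2,6-dien-1-yl]oxy}dimethylsilane | C1C/C=C(/C)[C@@H](O[Si](C)(C)C(C)(C)C)C/C=C1/C | intermediate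
6 | (5S,2Z,6Z)-5-[tert-butyl(dimethyl)silyl]oxy-2,6-dimethylcycloocta-2,6-dien-1-ol, both C1 epimers | OC1C/C=C(/C)[C@@H](O[Si](C)(C)C(C)(C)C)C/C=C1/C | intermediate
7 | (5S,2Z,6Z)-5-[tert-butyl(dimethyl)silyl]oxy-2,6-dimethylcycloocta-2,6-dien-1-one | O=C1C/C=C(/C)[C@@H](O[Si](C)(C)C(C)(C)C)C/C=C1/C | intermediate
8 | potassium dienolate of 7 (O–K on C9, C9=C6) | [K+].[O-]/C1=C/C=C(/C)[C@@H](O[Si](C)(C)C(C)(C)C)C/C=C1/C | intermediate
9 | (5S,2Z,6Z)-5-[tert-butyl(dimethyl)silyl]oxy-8-hydroxy-2,6-dimethylcycloocta-2,6-dien-1-one, both C8 epimers | O=C1C(O)/C=C(/C)[C@@H](O[Si](C)(C)C(C)(C)C)C/C=C1/C | intermediate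
10 | (5S,2Z,6Z)-5,8-bis[tert-butyl(dimethyl)silyloxy]-2,6-dimethylcycloocta-2,6-dien-1-one, both C8 epimers | O=C1C(O[Si](C)(C)C(C)(C)C)/C=C(/C)[C@@H](O[Si](C)(C)C(C)(C)C)C/C=C1/C | intermediate
11 | (E)-2-methylbut-2-en-1-ol | C/C=C(\C)CO | starting material
12 | [(2R,3R)-2,3-dimethyloxiran-2-yl]methanol | OC[C@@]1(C)O[C@@H]1C | intermediate
13 | (2S,3R)-2,3-dimethyloxirane-2-carboxylic acid | OC(=O)[C@@]1(C)O[C@@H]1C | intermediate
14 | (2S,3R)-2,3-dimethyloxirane-2-carbonyl chloride | ClC(=O)[C@@]1(C)O[C@@H]1C | intermediate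
15 | potassium enolate of 10 (O–K on C9, C9=C6) | [K+].[O-]/C1=C(O[Si](C)(C)C(C)(C)C)/C=C(/C)[C@@H](O[Si](C)(C)C(C)(C)C)C/C=C1/C | intermediate
16 | (5S,1Z,3Z,7Z)-2,5-bis[tert-butyl(dimethyl)silyloxy]-4,8-dimethylcycloocta-1,3,7-trien-1-yl (2S,3R)-2,3-dimethyloxirane-2-carboxylate | O(C(=O)[C@@]2(C)O[C@@H]2C)/C1=C(O[Si](C)(C)C(C)(C)C)/C=C(/C)[C@@H](O[Si](C)(C)C(C)(C)C)C/C=C1/C | intermediate
17 | dimethyl itaconate (dimethyl 2-methylidenebutanedioate) | COC(=O)CC(=C)C(=O)OC | starting material
18 | 3-(methoxycarbonyl)but-3-enoic acid | OC(=O)CC(=C)C(=O)OC | intermediate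
19 | methyl 4-chloro-2-methylidene-4-oxobutanoate | ClC(=O)CC(=C)C(=O)OC | intermediate
20 | methyl 2-methylidene-4-oxobut-3-enoate (vinylketene) | O=C=CC(=C)C(=O)OC | intermediate
21 | methyl (3S,6R,7S,9R)-3,6-bis[tert-butyl(dimethyl)silyloxy]-9-[(2S,3R)-2,3-dimethyloxirane-2-carbonyloxy]-8-oxo-6,9-cyclogermacra-1(10)Z,4Z,11(13)-trien-12-oate; cis-fused, with O6, O9, the C7 acrylate and O3 on one face | C=C(C(=O)OC)[C@@H]1C(=O)[C@@]2(OC(=O)[C@@]3(C)O[C@@H]3C)/C(C)=C\C[C@H](O[Si](C)(C)C(C)(C)C)/C(C)=C\[C@@]12O[Si](C)(C)C(C)(C)C | intermediate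
22 | methyl (3S,6R,7R,8S,9S)-3,6-bis[tert-butyl(dimethyl)silyloxy]-9-[(2S,3R)-2,3-dimethyloxirane-2-carbonyloxy]-8-hydroxy-6,9-cyclogermacra-1(10)Z,4Z,11(13)-trien-12-oate | C=C(C(=O)OC)[C@@H]1[C@H](O)[C@@]2(OC(=O)[C@@]3(C)O[C@@H]3C)/C(C)=C\C[C@H](O[Si](C)(C)C(C)(C)C)/C(C)=C\[C@@]12O[Si](C)(C)C(C)(C)C | intermediate
23 | methyl (3S,6R,7R,8S,9S)-3,6-bis[tert-butyl(dimethyl)silyloxy]-8-[(2S,3R)-2,3-dimethyloxirane-2-carbonyloxy]-9-hydroxy-6,9-cyclogermacra-1(10)Z,4Z,11(13)-trien-12-oate | C=C(C(=O)OC)[C@@H]1[C@H](OC(=O)[C@@]3(C)O[C@@H]3C)[C@@]2(O)/C(C)=C\C[C@H](O[Si](C)(C)C(C)(C)C)/C(C)=C\[C@@]12O[Si](C)(C)C(C)(C)C | intermediate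
24 | methyl (3S,6R,7R,8S,9S)-8-[(2S,3R)-2,3-dimethyloxirane-2-carbonyloxy]-3,6,9-trihydroxy-6,9-cyclogermacra-1(10)Z,4Z,11(13)-trien-12-oate | C=C(C(=O)OC)[C@@H]1[C@H](OC(=O)[C@@]3(C)O[C@@H]3C)[C@@]2(O)/C(C)=C\C[C@H](O)/C(C)=C\[C@@]12O | intermediate
25 | methyl (3S,6R,7R,8S,9S)-3-acetoxy-8-[(2S,3R)-2,3-dimethyloxirane-2-carbonyloxy]-6,9-dihydroxy-6,9-cyclogermacra-1(10)Z,4Z,11(13)-trien-12-oate | C=C(C(=O)OC)[C@@H]1[C@H](OC(=O)[C@@]3(C)O[C@@H]3C)[C@@]2(O)/C(C)=C\C[C@H](OC(C)=O)/C(C)=C\[C@@]12O | intermediate
26 | methyl (3S,7R,8S)-3-acetoxy-8-[(2S,3R)-2,3-dimethyloxirane-2-carbonyloxy]-6,9-dioxogermacra-1(10)Z,4Z,11(13)-trien-12-oate | C=C(C(=O)OC)[C@H]1C(=O)/C=C(/C)[C@@H](OC(C)=O)C/C=C(/C)C(=O)[C@H]1OC(=O)[C@@]2(C)O[C@@H]2C | intermediate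
27 | methyl (3S,6R,7S,8S,9R)-3-acetoxy-8-[(2S,3R)-2,3-dimethyloxirane-2-carbonyloxy]-6,9-dihydroxygermacra-1(10)Z,4Z,11(13)-trien-12-oate | C=C(C(=O)OC)[C@H]1[C@H](O)/C=C(/C)[C@@H](OC(C)=O)C/C=C(/C)[C@@H](O)[C@H]1OC(=O)[C@@]2(C)O[C@@H]2C | intermediate
28 | (3S,6R,7S,8S,9R)-3-acetoxy-9-hydroxy-8-[(2S,3R)-2,3-dimethyloxirane-2-carbonyloxy]germacra-1(10)Z,4Z,11(13)-trien-12,6-olide | C=C1C(=O)O[C@@H]2/C=C(/C)[C@@H](OC(C)=O)C/C=C(/C)[C@@H](O)[C@@H](OC(=O)[C@@]3(C)O[C@@H]3C)[C@@H]12 | target

**Step count and risks**

Total step count: 19 (steps 9–10 and 12–13 make the two side fragments). Longest linear sequence: 15 steps (1–8, 11, 14–19).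

Steps most likely to fail:

Step 14. The monosubstituted vinylketene may add too slowly to the tetrasubstituted, doubly oxygenated C6=C9 bond. Ketene dimerisation or simple C-acylation by silyl transfer could then win, and facial selectivity could erode at the temperature needed. The fallback replaces the ketene by a keteniminium ion. It sets out from 19, which with dimethylamine should give methyl 4-(dimethylamino)-2-methylidene-4-oxobutanoate F1. Triflic anhydride and 2,4,6-collidine should convert this amide into the keteniminium triflate F2, a far stronger electrophile that should add to 16 at −40 °C with the same regiochemistry to give the cyclobutaniminium triflate F3. Hydrolysis with aqueous NaHCO3 comes back to the route at 21.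

Step 19. Facial selectivity in the double carbonyl reduction may fail at C6, where the branched C7 could override the C5 alkenyl carbon as the large group, so that hydride is delivered to the wrong face at C6 while C9 is set correctly. The fallback is reduction followed by inversion. It sets out from 26, which under the same reduction conditions but without the acid treatment would then give the 6-epi (6S) diol ester F4. A Mitsunobu reaction with chloroacetic acid (PPh3, diisopropyl azodicarboxylate) should esterify the C6 allylic hydroxyl with inversion to the 6R chloroacetate F5. Thiourea and NaHCO3 in ethanol should remove the chloroacetyl group without touching the acetate, the epoxy ester or the methyl ester. This comes back to the route at 27, which is lactonised as in step 19.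

Step 15. Hydride may be delivered to the cyclobutanone syn to the C7 side chain. The C8 oxygen would then lie trans to the C9 ester, the acyl relay could not take place, and C8 would have the wrong configuration. The fallback installs the ester by substitution with inversion. It sets out from 10, whose potassium enolate 15 with trifluoroacetic anhydride should give the enol trifluoroacetate F6. Cycloaddition with 20 as in step 14 should give the cyclobutanone F7. NaBH4 in methanol should reduce the ketone and cleave the trifluoroacetate to the 8-epi diol F8. A Mitsunobu esterification of its secondary cyclobutanol with acid 13 (PPh3, diisopropyl azodicarboxylate; the tertiary C9 hydroxyl does not react) installs the epoxy ester with inversion and comes back to the route at 23.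

Further compounds
F1 | step 14 | methyl 4-(dimethylamino)-2-methylidene-4-oxobutanoate | CN(C)C(=O)CC(=C)C(=O)OC
F2 | step 14 | N-[3-(methoxycarbonyl)buta-1,3-dien-1-ylidene]-N-methylmethanaminium triflate (keteniminium salt) | C[N+](C)=C=CC(=C)C(=O)OC.[O-]S(=O)(=O)C(F)(F)F
F3 | step 14 | cyclobutaniminium triflate corresponding to 21 (C8=N+Me2 in place of C8=O) | C=C(C(=O)OC)[C@@H]1C(=[N+](C)C)[C@@]2(OC(=O)[C@@]3(C)O[C@@H]3C)/C(C)=C\C[C@H](O[Si](C)(C)C(C)(C)C)/C(C)=C\[C@@]12O[Si](C)(C)C(C)(C)C.[O-]S(=O)(=O)C(F)(F)F
F4 | step 19 | methyl (3S,6S,7S,8S,9R)-3-acetoxy-8-[(2S,3R)-2,3-dimethyloxirane-2-carbonyloxy]-6,9-dihydroxygermacra-1(10)Z,4Z,11(13)-trien-12-oate (6-epi-27) | C=C(C(=O)OC)[C@H]1[C@@H](O)/C=C(/C)[C@@H](OC(C)=O)C/C=C(/C)[C@@H](O)[C@H]1OC(=O)[C@@]2(C)O[C@@H]2C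
F5 | step 19 | 6-O-chloroacetyl derivative of 27 (6R) | C=C(C(=O)OC)[C@H]1[C@H](OC(=O)CCl)/C=C(/C)[C@@H](OC(C)=O)C/C=C(/C)[C@@H](O)[C@H]1OC(=O)[C@@]2(C)O[C@@H]2C
F6 | step 15 | (5S,1Z,3Z,7Z)-2,5-bis[tert-butyl(dimethyl)silyloxy]-4,8-dimethylcycloocta-1,3,7-trien-1-yl trifluoroacetate | O(C(=O)C(F)(F)F)/C1=C(O[Si](C)(C)C(C)(C)C)/C=C(/C)[C@@H](O[Si](C)(C)C(C)(C)C)C/C=C1/C
F7 | step 15 | cyclobutanone corresponding to 21 with a trifluoroacetate on O9 | C=C(C(=O)OC)[C@@H]1C(=O)[C@@]2(OC(=O)C(F)(F)F)/C(C)=C\C[C@H](O[Si](C)(C)C(C)(C)C)/C(C)=C\[C@@]12O[Si](C)(C)C(C)(C)C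
F8 | step 15 | methyl 3,6-bis[tert-butyl(dimethyl)silyloxy]-8,9-dihydroxy-6,9-cyclogermacra-1(10)Z,4Z,11(13)-trien-12-oate with the C8 hydroxyl trans to the C7 side chain (8-epi diol) | C=C(C(=O)OC)[C@@H]1[C@@H](O)[C@@]2(O)/C(C)=C\C[C@H](O[Si](C)(C)C(C)(C)C)/C(C)=C\[C@@]12O[Si](C)(C)C(C)(C)C
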